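**Assumption:** the target, 3,5,7,8,2'-pentamethoxyflavone, has no stereocentre, so it is one achiral compound and no enantiocontrol is needed.

**Retrosynthetic overview**
1. Target 12 ⇐ O-methylation of flavonol 11 ⇐ C3-oxygenation (epoxidation, then isomerisation) of flavone 9.
2. Flavone 9 ⇐ oxidative cyclisation of 2'-hydroxychalcone 8; ring C is the only ring built, and it is closed last.
3. Chalcone 8 ⇐ Claisen–Schmidt aldol condensation of acetophenone 5 (ring A) with 2-methoxybenzaldehyde 6 (ring B); this is the key C–C bond.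
4. Acetophenone 5 ⇐ Friedel–Crafts acetylation with ortho-demethylation of 1,2,3,5-tetramethoxybenzene 2 ⇐ 3,4,5-trimethoxyphenol 1.

**Route**

Step 1
Reactants: 1 3,4,5-trimethoxyphenol
Product: 2 1,2,3,5-tetramethoxybenzene
Conditions: MeI (1.5 equiv), K2CO3 (2 equiv), acetone, reflux, 12 h
Reagents that add atoms: iodomethane (MeI), CI
Why: Williamson O-methylation of the only phenol gives the symmetric tetramethyl ether; no stereocentre is involved.

Step 2
Reactants: 2 1,2,3,5-tetramethoxybenzene; 3 acetyl chloride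
Product: 5 1-(2-hydroxy-3,4,6-trimethoxyphenyl)ethanone, via tetramethoxyacetophenone 4 (not isolated)
Conditions: AlCl3 (2.5 equiv), Et2O, 0 °C to rt, 24 h; then ice/aq HCl
Reagents that add atoms: none
Why: Friedel–Crafts acylation occurs at one of the two equivalent free ring positions, and the AlCl3-chelated ortho-methoxy group that is buttressed by a neighbouring methoxy is then cleaved selectively to give the hydrogen-bonded 2-hydroxy ketone.

Step 3
Reactants: 5 1-(2-hydroxy-3,4,6-trimethoxyphenyl)ethanone; 6 2-methoxybenzaldehyde (1.2 equiv)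
Product: 8 (E)-1-(2-hydroxy-3,4,6-trimethoxyphenyl)-3-(2-methoxyphenyl)prop-2-en-1-one, via aldol adduct 7 (not isolated)
Conditions: KOH (50% aq, 6 equiv), EtOH, rt, 48 h; then 2 M aq HCl, 0 °C
Reagents that add atoms: none
Why: Claisen–Schmidt crossed aldol condensation: the methyl ketone enolate adds to the non-enolisable aldehyde and E1cB dehydration gives the thermodynamically favoured E-enone, erasing the carbinol stereocentre of 7.

Step 4
Reactants: 8 (E)-1-(2-hydroxy-3,4,6-trimethoxyphenyl)-3-(2-methoxyphenyl)prop-2-en-1-one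
Product: 9 5,7,8-trimethoxy-2-(2-methoxyphenyl)-4H-chromen-4-one
Conditions: I2 (0.1 equiv), DMSO, 130 °C, 3 h
Reagents that add atoms: none
Why: Iodine-catalysed oxidative cyclisation of a 2'-hydroxychalcone (6-endo oxa-Michael closure and dehydrogenation, with DMSO as terminal oxidant) closes ring C and gives the aromatic flavone without touching the aryl methyl ethers.

Step 5
Reactants: 9 5,7,8-trimethoxy-2-(2-methoxyphenyl)-4H-chromen-4-one
Product: 11 3-hydroxy-5,7,8-trimethoxy-2-(2-methoxyphenyl)-4H-chromen-4-one, via flavone 2,3-epoxide 10 (not isolated)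
Conditions: DMDO (ca. 0.08 M in acetone, 3 equiv), CH2Cl2, 0 °C to rt, 12 h; evaporate; then p-TsOH·H2O (0.1 equiv), CH2Cl2, rt, 1 h
Reagents that add atoms: dimethyldioxirane (DMDO), CC1(C)OO1
Why: Dioxirane epoxidation of the C2=C3 enol-ether double bond followed by acid-catalysed oxirane opening at C2 (oxocarbenium) and loss of H-3 gives the flavonol; the two transient stereocentres of racemic 10 are destroyed.

Step 6
Reactants: 11 3-hydroxy-5,7,8-trimethoxy-2-(2-methoxyphenyl)-4H-chromen-4-one
Product: 12 3,5,7,8-tetramethoxy-2-(2-methoxyphenyl)-4H-chromen-4-one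
Conditions: MeI (3 equiv), K2CO3 (3 equiv), acetone, reflux, 8 h
Reagents that add atoms: iodomethane (MeI), CI
Why: Williamson O-methylation of the only remaining hydroxyl (the chelated 3-OH) gives the achiral target.

**Compound list**
1 | 3,4,5-trimethoxyphenol | COc1cc(O)cc(OC)c1OC | starting material
2 | 1,2,3,5-tetramethoxybenzene | COc1cc(OC)c(OC)c(OC)c1 | intermediate
3 | acetyl chloride | CC(=O)Cl | starting material
4 | 1-(2,3,4,6-tetramethoxyphenyl)ethanone | CC(=O)c1c(OC)cc(OC)c(OC)c1OC | intermediate
5 | 1-(2-hydroxy-3,4,6-trimethoxyphenyl)ethanone | CC(=O)c1c(OC)cc(OC)c(OC)c1O | intermediate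
6 | 2-methoxybenzaldehyde | COc1ccccc1C=O | starting material
7 | rac-3-hydroxy-1-(2-hydroxy-3,4,6-trimethoxyphenyl)-3-(2-methoxyphenyl)propan-1-one | COc1ccccc1C(O)CC(=O)c1c(OC)cc(OC)c(OC)c1O | intermediate
8 | (E)-1-(2-hydroxy-3,4,6-trimethoxyphenyl)-3-(2-methoxyphenyl)prop-2-en-1-one | COc1ccccc1/C=C/C(=O)c1c(OC)cc(OC)c(OC)c1O | intermediate
9 | 5,7,8-trimethoxy-2-(2-methoxyphenyl)-4H-chromen-4-one | COc1ccccc1-c1cc(=O)c2c(OC)cc(OC)c(OC)c2o1 | intermediate
10 | rac-2,3-epoxy-5,7,8-trimethoxy-2-(2-methoxyphenyl)chroman-4-one (cis-fused oxirane) | COc1ccccc1C12OC1C(=O)c1c(OC)cc(OC)c(OC)c1O2 | intermediate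
11 | 3-hydroxy-5,7,8-trimethoxy-2-(2-methoxyphenyl)-4H-chromen-4-one | COc1ccccc1-c1oc2c(OC)c(OC)cc(OC)c2c(=O)c1O | intermediate
12 | 3,5,7,8-tetramethoxy-2-(2-methoxyphenyl)-4H-chromen-4-one (3,5,7,8,2'-pentamethoxyflavone) | COc1ccccc1-c1oc2c(OC)c(OC)cc(OC)c2c(=O)c1OC | target

**Step count and risks**
Total steps: 6. Longest linear sequence: 6 steps (1 → 2 → 5 → 8 → 9 → 11 → 12).

The three steps most likely to fail, in decreasing order of risk, are step 5, step 2 and step 4. The fallbacks are given below in step order.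

Step 2 (which ortho-methoxy group is cleaved, and over-demethylation by AlCl3). The product is checked by NOE: in 5 the lone aromatic H sits between two methoxy groups, whereas in the 2-hydroxy-4,5,6-trimethoxy isomer it has only one methoxy neighbour. The fallback sets out from 2 and comes back at 5, and it separates C–C bond formation from ether cleavage. Directed ortho-lithiation of 2 (n-BuLi, TMEDA, THF, 0 °C) at the position flanked by two methoxy groups gives 2,3,4,6-tetramethoxyphenyllithium F1. This adds to N-methoxy-N-methylacetamide at −78 °C to give the lithium hemiaminal adduct F2, which collapses on dilute aq HCl work-up to ketone 4, now isolated and purified. A separate chelation-controlled mono-demethylation with BCl3 (1.1 equiv, CH2Cl2, −78 to 0 °C) stops cleanly at the mono-phenol 5.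

Step 4 (incomplete oxidation, or partial loss of the 5-methoxy group by HI at 130 °C). The fallback sets out from 8 and comes back at 9 in two separate operations. Base-mediated oxa-Michael isomerisation (NaOAc, EtOH, reflux) gives racemic 5,7,8-trimethoxy-2-(2-methoxyphenyl)chroman-4-one F3. This is then dehydrogenated with DDQ (dioxane, reflux) to flavone 9; the flavanone stereocentre is removed in the process.

Step 5 (sluggish epoxidation of the hindered, twisted 2-aryl enol ether, or ring oxidation by DMDO). The fallback sets out from 9 and comes back at 11 by an anionic instead of an electrophilic oxygenation. Deprotonation at C-3 with LiN(iPr)2 (THF, −78 °C) gives 3-lithio-5,7,8-trimethoxy-2-(2-methoxyphenyl)chromen-4-one F4. Trapping with B(OMe)3 gives lithium trimethoxy[5,7,8-trimethoxy-2-(2-methoxyphenyl)-4-oxochromen-3-yl]borate F5. Oxidation of the C–B bond with H2O2/AcOH (0 °C to rt) delivers flavonol 11.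

**Further compounds**
F1 | step 2 | 2,3,4,6-tetramethoxyphenyllithium | [Li]c1c(OC)cc(OC)c(OC)c1OC
F2 | step 2 | lithium 1-[methoxy(methyl)amino]-1-(2,3,4,6-tetramethoxyphenyl)ethan-1-olate | [Li+].CC([O-])(N(C)OC)c1c(OC)cc(OC)c(OC)c1OC
F3 | step 4 | rac-5,7,8-trimethoxy-2-(2-methoxyphenyl)chroman-4-one | COc1ccccc1C1CC(=O)c2c(OC)cc(OC)c(OC)c2O1
F4 | step 5 | 3-lithio-5,7,8-trimethoxy-2-(2-methoxyphenyl)-4H-chromen-4-one | [Li]c1c(-c2ccccc2OC)oc2c(OC)c(OC)cc(OC)c2c1=O
F5 | step 5 | lithium trimethoxy[5,7,8-trimethoxy-2-(2-methoxyphenyl)-4-oxo-4H-chromen-3-yl]borate | [Li+].CO[B-](OC)(OC)c1c(-c2ccccc2OC)oc2c(OC)c(OC)cc(OC)c2c1=O
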